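You ask how steeply the rate of making target follows free catalyst and coupling partner at 20 % conversion.

| setting | zeta | gamma | flask |
|---|---|---|---|
| substrate | 0.30 M | 0.30 M | 0.30 M |
| coupling partner | 0.25 equiv | 0.38 equiv | 0.500 equiv |
| free catalyst | 10 mol% | 10 mol% | 10 mol% |
| remark | run made earlier | run made earlier |  |

- zeta (time / min: target / %, substrate / %): 5.00: 18.1, 0; 10.0: 20.6, 0; 15.0: 22.1, 0; 20.0: 23.8, 0; 25.0: 23.3, 0.6
- gamma (time / min: target / %, substrate / %): 5.00: 23.3, 0; 10.0: 26.5, 0.1; 15.0: 26.8, 0; 20.0: 29.2, 1.2; 25.0: 27.1, 0.8

(each reading ± 1 percentage point)

* apparent order in free catalyst when 20 % of the substrate are converted (percent change of the rate of making target for one percent more free catalyst charged)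
* apparent order in coupling partner when 20 % of the substrate are converted (percent change of the rate of making target for one percent more coupling partner charged)

Take the given numbers in turn. The substrate readings add little: zeta already shows 0 % at 5.00 min, so in zeta 20 % conversion is passed before the first reading. The catalyst loading is 10 mol% in zeta and 10 mol% in gamma, so an error in the order in free catalyst would not show in either run. The target readings at 5.00 min carry the partner order, and zeta's reading is lower than gamma's, so one scatter weighs more on zeta's.

From them I reckon the partner slope, 0.603, the percent change of target yield for one percent more coupling partner charged. One scatter on zeta's reading moves it by 0.132. At 25.0 min the same slope reads 0.361. Now join the ends: if partner enters one bimolecular step, the order at the very start is 1, while the slope read at 25.0 min is lower than the one read at 5.00 min. So I place the order asked for between 0.603 and 1.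

The forecast gives 0.6 for coupling partner and 0.8 for free catalyst, saying of the latter: “I guess just under first order, with wide limits”. Its partner figure is the lower end of my range.

The new flask gives 0.92 in coupling partner and 0.45 in free catalyst.

    substrate + free catalyst → catalyst intermediate A (k = 2.00 /M/s)
    coupling partner + catalyst intermediate A ⇌ catalyst intermediate B (K = 3.30 /M, k = 0.790 /M/s)
    catalyst intermediate B → free catalyst + target (k = 0.0890 /s)
    2 substrate → self-condensation product (k = 0.130 /M/s)

The order in coupling partner is higher than the partner slope of 0.603, by 0.317. At 20 % conversion in the new flask, catalyst intermediate A holds 60.0 % of the catalyst. Carried from gamma's charge to the new flask, the partner slope predicts 27.5 % target at 5.00 min; the new flask holds 26.4 % at 4.00 min and 28.7 % at 20.0 min.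

(The data are calculated from invented constants.)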